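(The readings were generated by integration from invented constants; the scatter is artificial.)

2.00 mM is the spare s of this flask: the incoming ligand charged, less the two that each starting complex takes up. Below zero, incoming ligand is the limiting reagent, and complex with two exchanged cannot pass the incoming ligand charged divided by two; above zero that ceiling is gone, and the runs must show what holds the yield.

| flask | starting complex | incoming ligand | leaving ligand | remark | time |
|---|---|---|---|---|---|
| dusk | 2 mM | 6 mM | 2 mM | run made earlier |  |
| midnight | 2 mM | 6 mM | 8 mM | run made earlier |  |
| flask | 2.0 mM | 6.00 mM | 4.00 mM |  | 6.0 min |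

| run | time / min | complex with two exchanged / % | starting complex / % |
|---|---|---|---|
| dusk | 0.417 | 85.8 | 4.3 |
| dusk | 0.833 | 96.0 | 1.1 |
| dusk | 2.00 | 97.2 | 0 |
| dusk | 5.00 | 99.3 | 2.2 |
| midnight | 1.33 | 96.5 | 2.0 |
| midnight | 2.50 | 98.1 | 1.4 |
| midnight | 4.00 | 96.6 | 1.8 |
| midnight | 5.00 | 96.3 | 1.3 |

(standard deviation of a reading: 1 percentage point)

- a reading or a percentage of complex with two exchanged counts all its forms, free or not

1. equivalents of incoming ligand to starting complex, everything else as given, that leave most complex with two exchanged at 6.0 min
2. the amount of complex with two exchanged then, in percent of the starting complex charged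
3. the amount of complex with two exchanged with the amounts as given

Take the settings in turn. The 6.0 min you need not know well, for the midnight run reads 96.5 % at 1.33 min and 96.3 % at 5.00 min. Leaving ligand you need only roughly: going from 2 mM to 8 mM at the same s of 2.00 mM, the mean reading from 2.00 min on goes from 98.2 % to 97.0 %. The two charges inside s you must know well, since s is a difference: a relative slip in incoming ligand reaches it enlarged 3.00 times, one in starting complex 2.00 times. With s at 2.00 mM and 4.00 mM of leaving ligand, which lies between the two runs, I expect a reading between 97.0 % and 98.2 %, and 33.3 % of the incoming ligand left over.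

The forecast gives 97.7 % as charged and 99.2 % at 5 equiv, holding: “The optimum is therefore a shallow, open-ended excess”. The flask gives 98.0 % as charged, and at best 98.2 % at 3.40 equiv.

    complex with one exchanged + incoming ligand ⇌ leaving ligand + complex with two exchanged (K = 66.0, k = 55.0 L mol⁻¹ s⁻¹)
    starting complex + incoming ligand ⇌ leaving ligand + complex with one exchanged (K = 4.20, k = 72.0 L mol⁻¹ s⁻¹)
    crystals ⇌ complex with two exchanged, rate k3*(cs3 - [complex with two exchanged]) while solid is left; crystals form when [complex with two exchanged] > cs3 (solubility = 0.210 mM, k = 2.10 s⁻¹)
    complex with two exchanged + incoming ligand ⇌ leaving ligand + complex with three exchanged (K = 0.290, k = 240 L mol⁻¹ s⁻¹)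

In the flask, the step from complex with one exchanged to complex with two exchanged, taken alone and both ways together, relaxes at the asked time with a half-life of 0.0974 min, far shorter than the 6.0 min allowed, and what stands there is the same at ten times the time, which is thermodynamic control. The flask keeps 34 % of its incoming ligand, against the 33.3 % reckoned from s. With 3.6 mM of incoming ligand and all else held, s becomes −0.400 mM, so the ceiling is 90.0 % of the starting complex charged; that neighbour flask gives 79.4 %, with 17.0 % of starting complex still there.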